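A flat target under a falling electrophile is impossible unless target is spent as fast as it is made, and the eta run looks like that.

common to all: electrophile 0.029 M

| run | nucleophile | remark | time |
|---|---|---|---|
| eta | 1.3 equiv | run made earlier |  |
| epsilon | 1.6 equiv | run made earlier |  |
| autumn | 1.20 equiv |  | 40 min |
| midnight | 1.80 equiv |  | 40 min |

- eta (time / min: electrophile / %, target / %): 4.00: 59, 39; 10.0: 45, 44; 20.0: 28, 38; 30.0: 22, 42; 40.0: 15, 40
- epsilon (time / min: electrophile / %, target / %): 8.00: 41, 49; 15.0: 33, 48; 25.0: 20, 48; 30.0: 17, 46; 40.0: 9, 44

(standard deviation of a reading: 1.5 percentage points)

* part of the electrophile that has reacted at the end, autumn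
* part of the electrophile that has reacted at the end, midnight
* what raising the equivalents of nucleophile from its lowest to its highest value here does to the part of the electrophile that has reacted (changes below 5 percentage points count as none) (no change / it falls / it rises)

- in percentages every species weighs as the electrophile in it: one side product counts as two
- the earlier runs were read with a standard deviation of 1.5 percentage points
- steps that have been proposed: electrophile + target -> side product; nucleophile + acid set free <-> protonated nucleophile; 2 nucleophile -> homo dimer; electrophile + nucleophile -> acid set free + target; acid set free -> by-product carried off

In eta, from 10.0 min to 40.0 min, the electrophile falls from 45 % to 15 % while target reads 44 % and then 40 %. The proposed step electrophile + target -> side product fits this: with target held, the electrophile decays pseudo-first-order. I name the tail constant, the log fall of the electrophile per minute per fraction of the charge standing as target. Eta reads 0.0872 min⁻¹, and epsilon, from 8.00 min to 40.0 min, reads 0.102 min⁻¹, so I carry 0.0945 min⁻¹. Epsilon ends with 44 % of target against 40 % in eta, so I expect conversion to rise with nucleophile, but I put no number on it.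

The forecast says 82 % for autumn, 93 % for midnight and, for the trend, it rises, from “about 1.4 log units per equivalent”.

The flask gives 81.9 % for autumn and 90.7 % for midnight, a change of 8.7 percentage points: it rises.

    electrophile + target → side product (k = 1.49 M⁻¹ min⁻¹)
    nucleophile + acid set free ⇌ protonated nucleophile, settled at all times (K = 1700 M⁻¹)
    2 nucleophile → homo dimer (k = 5.36 M⁻¹ min⁻¹)
    electrophile + nucleophile → acid set free + target (k = 10.1 M⁻¹ min⁻¹)
    acid set free → by-product carried off (k = 0.0691 min⁻¹)

The flask holds what a conversion figure does not show: part of that conversion is electrophile burnt on target. Without that step autumn falls from 81.9 % to 63.2 % and midnight from 90.7 % to 75.7 %, so it adds 19 points in autumn and 15 points in midnight, and the gap between the two flasks reads 12 points without it and 8.7 points with it. That gap is due to the extra equivalents of nucleophile in midnight: on the equivalents of autumn, midnight gives 81.9 % instead of 90.7 %. In autumn the tail constant takes 32.3 % at 20.0 min to 16.0 % at 40.0 min, where the flask holds 18.1 %. Autumn read at 2.5 h, with target at 35.9 %, comes out at 0.431 % by the tail constant and holds 0.65 %.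

The data are simulated for substances that don't exist, noise included.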